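**Retrosynthetic overview**

- The target is ent-labda-7,13E-diene-15,17-diol acylated at O15 by 30-hydroxytriacontanoic acid. The acyl chain is cut between C5 and C6 and made there as a C5=C6 olefin: the terpenyl hex-5-enoate and hexacos-25-en-1-ol are joined by protecting-group-free olefin cross-metathesis, then the new olefin is saturated with diimide.
- Enabling feature: the only C=C bonds of the target, C7=C8 in ring B and C13=C14 in the side chain, are trisubstituted and flanked by the allylic oxygens at C17 and C15, whereas the acyl part is an unbranched, stereocentre-free C30 chain. A 1,2-disubstituted olefin can therefore be made and erased inside the chain while both hydroxyls, the allylic ester and both terpene olefins stay untouched.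
- Terpene half: (−)-copalic acid supplies all twenty carbons, the trans-decalin (rings A and B are bought; no ring is formed in the route) and the stereocentres C5, C9 and C10. C8=C17 goes via the epoxide to C7=C8/C17-OH, and the C15 acid level keeps O15 and O17 distinct until the hexenoate is in place.
- Chain half: hexacos-25-en-1-ol from 10-bromodec-1-ene and methyl 16-bromohexadecanoate by copper-catalysed Grignard coupling and reduction.

Key step: step 10

Assumption: (−)-copalic acid (compound 1), the main diterpene acid of commercial copaiba oleoresin and sold as an isolated natural product, is taken as the purchasable chiral-pool material; its (5R,9R,10R) decalin has the absolute configuration of the target.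

**Route**

Step 1
Reactants: 1 (−)-copalic acid (ent-labda-8(17),13E-dien-15-oic acid)
Product: 2 isopropyl ent-labda-8(17),13E-dien-15-oate
Conditions: 2-iodopropane, K2CO3, DMF, 40 °C
Reagents that add atoms: 2-iodopropane, CC(C)I
Why: Carboxylate O-alkylation (SN2 esterification) leaves both olefins untouched, and the isopropyl ester is chosen so that the isopropoxide reagent of step 3 cannot scramble the ester group.

Step 2
Reactants: 2 isopropyl ent-labda-8(17),13E-dien-15-oate
Product: 3 isopropyl (8S)-8,17-epoxy-ent-labd-13E-en-15-oate
Conditions: mCPBA, NaHCO3, CH2Cl2, 0 °C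
Reagents that add atoms: mCPBA, OOC(=O)c1cccc(Cl)c1
Why: Prilezhaev epoxidation should be chemoselective for the electron-rich exocyclic C8=C17 olefin because C13=C14 is deactivated by conjugation with the ester, and the peracid should approach C8 from the face opposite the axial C10 methyl to give mainly the (8S)-epoxide, a stereocentre that is erased again in step 3.

Step 3
Reactants: 3 isopropyl (8S)-8,17-epoxy-ent-labd-13E-en-15-oate
Product: 4 isopropyl 17-hydroxy-ent-labda-7,13E-dien-15-oate
Conditions: Al(OiPr)3 (1.5 equiv), toluene, reflux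
Reagents that add atoms: none
Why: Aluminium-isopropoxide-mediated epoxide-to-allylic-alcohol isomerization (syn β-elimination through a cyclic transition state) should remove the accessible secondary H7 rather than the hindered tertiary H9 and open the C8–O bond, giving the trisubstituted C7=C8 olefin and the primary C17 alcohol while the weakly basic alkoxide leaves the enoate alone.

Step 4
Reactants: 4 isopropyl 17-hydroxy-ent-labda-7,13E-dien-15-oate
Product: 5 isopropyl 17-(tert-butyldimethylsilyloxy)-ent-labda-7,13E-dien-15-oate
Conditions: TBSCl, imidazole, DMF, rt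
Reagents that add atoms: TBSCl, CC(C)(C)[Si](C)(C)Cl
Why: Standard silylation of the only hydroxyl masks O17 so that O15, released in step 5, is the single acylation site.

Step 5
Reactants: 5 isopropyl 17-(tert-butyldimethylsilyloxy)-ent-labda-7,13E-dien-15-oate
Product: 6 17-(tert-butyldimethylsilyloxy)-ent-labda-7,13E-dien-15-ol
Conditions: DIBAL-H (2.5 equiv), CH2Cl2, −78 → 0 °C; Rochelle salt work-up
Reagents that add atoms: none
Why: DIBAL-H 1,2-reduction of the α,β-unsaturated ester gives the allylic alcohol with retention of the 13E geometry and does not touch the silyl ether or the ring olefin.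

Step 6
Reactants: 6 17-(tert-butyldimethylsilyloxy)-ent-labda-7,13E-dien-15-ol; 7 hex-5-enoic acid
Product: 8 17-(tert-butyldimethylsilyloxy)-ent-labda-7,13E-dien-15-yl hex-5-enoate
Conditions: DIC, DMAP (cat.), CH2Cl2, 0 °C → rt
Reagents that add atoms: none
Why: Steglich esterification acylates the unhindered primary allylic alcohol under neutral conditions that cannot ionize the allylic C15–O bond.

Step 7
Reactants: 8 17-(tert-butyldimethylsilyloxy)-ent-labda-7,13E-dien-15-yl hex-5-enoate
Product: 9 17-hydroxy-ent-labda-7,13E-dien-15-yl hex-5-enoate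
Conditions: HF·pyridine, pyridine, THF, 0 °C → rt
Reagents that add atoms: none
Why: Buffered fluoride desilylation cleaves the primary allylic TBS ether without affecting the allylic ester or any olefin.

Step 8
Reactants: 10 10-bromodec-1-ene; 11 methyl 16-bromohexadecanoate
Product: 13 methyl hexacos-25-enoate, via dec-9-enylmagnesium bromide 12 (not isolated)
Conditions: Mg, THF, 40 °C; then 11, Li2CuCl4 (3 mol %), THF/NMP, −10 → 0 °C
Reagents that add atoms: none
Why: Copper-catalysed Grignard alkyl–alkyl cross-coupling of a primary alkylmagnesium bromide with a primary bromide should outpace addition to the ester at low temperature in THF/NMP, and the terminal olefin is inert.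

Step 9
Reactants: 13 methyl hexacos-25-enoate
Product: 14 hexacos-25-en-1-ol
Conditions: LiAlH4, THF, 0 °C
Reagents that add atoms: none
Why: Hydride reduction of the ester gives the primary alcohol and leaves the isolated terminal olefin untouched.

Step 10
Reactants: 9 17-hydroxy-ent-labda-7,13E-dien-15-yl hex-5-enoate; 14 hexacos-25-en-1-ol
Product: 15 17-hydroxy-ent-labda-7,13E-dien-15-yl (5E)-30-hydroxytriacont-5-enoate (E/Z mixture expected, E drawn)
Conditions: 14 (3 equiv), Hoveyda–Grubbs II (5 mol %), 1,4-benzoquinone (10 mol %), CH2Cl2, 40 °C, argon sparge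
Reagents that add atoms: none
Why: Olefin cross-metathesis (Ru alkylidene, [2+2] cycloaddition to a metallacyclobutane and cycloreversion at each terminal olefin, loss of ethene) joins C5 of the hexenoate to C25 of the alkenol; the closest precedent is cross-metathesis of two unhindered monosubstituted olefins that carry free hydroxyl and ester groups. No ring is closed and no stereocentre is formed, and the geometry of the new C5=C6 bond is irrelevant because both isomers converge in step 11. The selectivity needed is reaction at the terminal olefin only, which the trisubstitution of C7=C8 and C13=C14 and the branching at C8/C9 and C13 should secure at 40 °C, so the ring-B allylic alcohol and the O15 allylic ester can stay unprotected. Cross- over self-coupling of 9 is favoured by the threefold excess of the cheap alkenol and by the reversibility of metathesis, since the homodimer of 14 is itself a competent partner, and removal of ethene drives conversion. Benzoquinone should suppress Ru–H double-bond migration, which would otherwise shorten the chain by one carbon or isomerize the C17 allylic alcohol.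

Step 11
Reactants: 15 17-hydroxy-ent-labda-7,13E-dien-15-yl (5E)-30-hydroxytriacont-5-enoate
Product: 16 17-hydroxy-ent-labda-7,13E-dien-15-yl 30-hydroxytriacontanoate (CNP0329077.1)
Conditions: 2-nitrobenzenesulfonyl hydrazide (NBSH, excess, in portions), Et3N, CH2Cl2, rt
Reagents that add atoms: none
Why: Diimide reduction is a concerted syn transfer of H2 whose rate falls steeply with olefin substitution, so the 1,2-disubstituted C5=C6 bond should be saturated in preference to the trisubstituted C7=C8 and C13=C14 bonds, with no metal present that could hydrogenolyse the allylic ester.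

**Compound list**

1 | (−)-copalic acid, (5R,9R,10R)-ent-labda-8(17),13E-dien-15-oic acid | C/C(=C\C(=O)O)CC[C@@H]1C(=C)CC[C@@H]2C(C)(C)CCC[C@@]12C | starting material
2 | isopropyl ent-labda-8(17),13E-dien-15-oate | C/C(=C\C(=O)OC(C)C)CC[C@@H]1C(=C)CC[C@@H]2C(C)(C)CCC[C@@]12C | intermediate
3 | isopropyl (5R,8S,9S,10R)-8,17-epoxy-ent-labd-13E-en-15-oate (epoxide oxygen on the face opposite the C10 methyl) | C/C(=C\C(=O)OC(C)C)CC[C@@H]1[C@]2(CO2)CC[C@@H]3C(C)(C)CCC[C@@]13C | intermediate
4 | isopropyl (5R,9S,10R)-17-hydroxy-ent-labda-7,13E-dien-15-oate | C/C(=C\C(=O)OC(C)C)CC[C@@H]1C(CO)=CC[C@@H]2C(C)(C)CCC[C@@]12C | intermediate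
5 | isopropyl 17-(tert-butyldimethylsilyloxy)-ent-labda-7,13E-dien-15-oate | C/C(=C\C(=O)OC(C)C)CC[C@@H]1C(CO[Si](C)(C)C(C)(C)C)=CC[C@@H]2C(C)(C)CCC[C@@]12C | intermediate
6 | 17-(tert-butyldimethylsilyloxy)-ent-labda-7,13E-dien-15-ol | C/C(=C\CO)CC[C@@H]1C(CO[Si](C)(C)C(C)(C)C)=CC[C@@H]2C(C)(C)CCC[C@@]12C | intermediate
7 | hex-5-enoic acid | C=CCCCC(=O)O | starting material
8 | 17-(tert-butyldimethylsilyloxy)-ent-labda-7,13E-dien-15-yl hex-5-enoate | C/C(=C\COC(=O)CCCC=C)CC[C@@H]1C(CO[Si](C)(C)C(C)(C)C)=CC[C@@H]2C(C)(C)CCC[C@@]12C | intermediate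
9 | (5R,9S,10R)-17-hydroxy-ent-labda-7,13E-dien-15-yl hex-5-enoate | C/C(=C\COC(=O)CCCC=C)CC[C@@H]1C(CO)=CC[C@@H]2C(C)(C)CCC[C@@]12C | intermediate
10 | 10-bromodec-1-ene | C=CCCCCCCCCBr | starting material
11 | methyl 16-bromohexadecanoate | BrCCCCCCCCCCCCCCCC(=O)OC | starting material
12 | dec-9-enylmagnesium bromide | C=CCCCCCCCC[Mg]Br | intermediate
13 | methyl hexacos-25-enoate | C=CCCCCCCCCCCCCCCCCCCCCCCCC(=O)OC | intermediate
14 | hexacos-25-en-1-ol | C=CCCCCCCCCCCCCCCCCCCCCCCCCO | intermediate
15 | 17-hydroxy-ent-labda-7,13E-dien-15-yl (5E)-30-hydroxytriacont-5-enoate | C/C(=C\COC(=O)CCC/C=C/CCCCCCCCCCCCCCCCCCCCCCCCO)CC[C@@H]1C(CO)=CC[C@@H]2C(C)(C)CCC[C@@]12C | intermediate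
16 | (5R,9S,10R)-17-hydroxy-ent-labda-7,13E-dien-15-yl 30-hydroxytriacontanoate (CNP0329077.1) | C/C(=C\COC(=O)CCCCCCCCCCCCCCCCCCCCCCCCCCCCCO)CC[C@@H]1C(CO)=CC[C@@H]2C(C)(C)CCC[C@@]12C | target

**Step count and risks**

Total steps: 11. Longest linear sequence: 9 steps (steps 1–7, 10 and 11, from compound 1).

Steps most likely to fail:

Step 3. The elimination may run toward C9 and give the tetrasubstituted C8=C9 isomer, or the Lewis-acidic aluminium may trigger a 1,2-hydride shift of the opened epoxide to the C8 aldehyde (Meinwald rearrangement), which would then be reduced in the Meerwein–Ponndorf–Verley manner. The fallback sets out from 2 and comes back at 4 without an epoxide. Allylic hydroxylation of the exocyclic olefin of 2 with catalytic SeO2 and t-BuOOH in CH2Cl2 (ene reaction at C17, then [2,3]-shift that returns oxygen to C7 on the face opposite the C10 methyl) should give isopropyl (7S)-7-hydroxy-ent-labda-8(17),13E-dien-15-oate F1. A rhenium-oxo-catalysed 1,3-allylic transposition (Ph3SiOReO3, Et2O, 0 °C) should then move the hydroxyl to C17 and the double bond to C7=C8 under thermodynamic control, giving 4.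

Step 10. Statistical self-metathesis of 9 may compete, or the terminal double bonds may migrate before metathesis so that chain-shortened homologues form. The fallback sets out from 9 and 14 and comes back at 15; it makes the union intramolecular through a temporary silicon tether. Compound 9 is silylated at O17 with excess iPr2SiCl2/imidazole and the chlorosilane is quenched with 14, giving 17-{[(hexacos-25-en-1-yloxy)di(propan-2-yl)silyl]oxy}-ent-labda-7,13E-dien-15-yl hex-5-enoate F2. Ring-closing metathesis at high dilution (Grubbs II, CH2Cl2, 40 °C) should form the same C5=C6 bond and close the 42-membered O17,O30-diisopropylsilylene-bridged (5E)-macrocycle F3. HF·pyridine then removes the tether and gives 15.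

Step 11. The trisubstituted C13=C14 or C7=C8 bond may begin to be reduced before the disubstituted olefin is consumed, or conversion may stall. The fallback sets out from 8 and 14 and comes back at 16; it keeps the silyl ether through the union and replaces diimide by a sterically gated metal hydrogenation on a substrate with no free allylic alcohol. Cross-metathesis of 8 with 14 under the conditions of step 10 should give 17-(tert-butyldimethylsilyloxy)-ent-labda-7,13E-dien-15-yl (5E)-30-hydroxytriacont-5-enoate F4. Hydrogenation with RhCl(PPh3)3 under 1 atm H2 in benzene should saturate only the 1,2-disubstituted olefin and give 17-(tert-butyldimethylsilyloxy)-ent-labda-7,13E-dien-15-yl 30-hydroxytriacontanoate F5. HF·pyridine in THF then releases 16.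

**Further compounds**

F1 | step 3 | isopropyl (7S)-7-hydroxy-ent-labda-8(17),13E-dien-15-oate | C/C(=C\C(=O)OC(C)C)CC[C@@H]1C(=C)[C@@H](O)C[C@@H]2C(C)(C)CCC[C@@]12C
F2 | step 10 | 17-{[(hexacos-25-en-1-yloxy)di(propan-2-yl)silyl]oxy}-ent-labda-7,13E-dien-15-yl hex-5-enoate | C/C(=C\COC(=O)CCCC=C)CC[C@@H]1C(CO[Si](C(C)C)(C(C)C)OCCCCCCCCCCCCCCCCCCCCCCCCC=C)=CC[C@@H]2C(C)(C)CCC[C@@]12C
F3 | step 10 | 42-membered O17,O30-diisopropylsilylene-bridged (5E)-macrocycle | C/C(=C\COC(=O)CCC/C=C/CCCCCCCCCCCCCCCCCCCCCCCCO[Si](C(C)C)(C(C)C)OC3)CC[C@@H]1C3=CC[C@@H]2C(C)(C)CCC[C@@]12C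
F4 | step 11 | 17-(tert-butyldimethylsilyloxy)-ent-labda-7,13E-dien-15-yl (5E)-30-hydroxytriacont-5-enoate | C/C(=C\COC(=O)CCC/C=C/CCCCCCCCCCCCCCCCCCCCCCCCO)CC[C@@H]1C(CO[Si](C)(C)C(C)(C)C)=CC[C@@H]2C(C)(C)CCC[C@@]12C
F5 | step 11 | 17-(tert-butyldimethylsilyloxy)-ent-labda-7,13E-dien-15-yl 30-hydroxytriacontanoate | C/C(=C\COC(=O)CCCCCCCCCCCCCCCCCCCCCCCCCCCCCO)CC[C@@H]1C(CO[Si](C)(C)C(C)(C)C)=CC[C@@H]2C(C)(C)CCC[C@@]12C
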